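# Proposed synthesis of (2S)-6-farnesyl-5,7,3′,5′-tetrahydroxyflavanone (CNP0186816.1)

Abbreviations: "farnesyl" = (2E,6E)-3,7,11-trimethyldodeca-2,6,10-trien-1-yl; MOM = methoxymethyl; TIPS = tri(propan-2-yl)silyl. Flavanone numbering: O1, C2, C3, C4, C4a, C5–C8, C8a; ring A is the fused benzene ring, ring C the pyranone ring, ring B the 2-aryl group.

## Analysis of the target

The target 19 is a flavanone: ring A carries hydroxyls at C5 and C7 and an all-E farnesyl chain at C6 between them, ring C is a dihydropyranone (O1, C2, C3, C4=O), and ring B is a 3,5-dihydroxyphenyl group on C2. C2 is the only stereocentre and has the S configuration (O1 > ring B > C3 > H). It is a benzylic ether carbon β to the C4 ketone, so it can be lost by retro-oxa-Michael opening to the 2′-hydroxychalcone whenever the C3 enolate forms under basic conditions, and no other stereocentre can restore it. The farnesyl chain has three trisubstituted alkenes, two of fixed E geometry, which are sensitive to acid (cyclisation onto the flanking 5-OH or 7-OH to chromans, cation–olefin cyclisation), to electrophilic halogen and to hydrogenation catalysts. The hard points are placing the chain at C6 and not at C8, setting and keeping the labile C2 centre, and freeing four phenols at the end without harming the chain. The strategy rests on C4: it is a single carbonyl carbon bonded only to C4a and C3, and C3–C2 is a two-carbon unit carrying ring B. At the flavone oxidation level ring C therefore splits into an ortho-iodophenol (C4a–I, O1–H), carbon monoxide (C4) and an arylacetylene (C3≡C2–ring B). The ring A piece with farnesyl para to the free hydroxyl is mirror-symmetric, so its two ortho positions are identical and the C6/C8 question is settled before ring C exists.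

## Retrosynthetic reasoning

**19 ⇒ 18.** The four phenolic O–H bonds are traced back to MOM acetals. These groups direct the ring A metalation and are inert to organolithium and copper reagents, to the amine/CO/palladium conditions and to hydride. The forward step must cleave four acetals without protonating the chain alkenes and without opening ring C.

**18 ⇒ 16 (through 17).** The C2–H bond is cut, which takes the flavanone back to the planar flavone 16. C2 is then introduced by a reagent-controlled conjugate hydride addition one step before the end, so only one mild step remains in which it could be lost. The forward reaction must add hydride to C2 of a deactivated vinylogous ester from one face and leave the ketone and three isolated alkenes untouched. The enolate is held as silyl enol ether 17 until work-up, which blocks ring opening.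

**16 ⇒ 9 + 12 + 13.** Three bonds of ring C are cut: C4a–C4, C4–C3 and O1–C2. C4 is the natural place to cut because it has only two carbon neighbours and can come from 13. What remains is an aryl iodide with a free ortho hydroxyl (9) and a terminal alkyne bearing ring B (12). Both halves arrive with all oxygens and the side chain in place, so no regiochemical decision is left for the assembled core. The forward reaction has to insert 13 before the alkyne couples and has to close the six-membered ring, not the five-membered one.

**12 ⇒ 11 ⇒ 10.** The alkyne C≡C bond is traced to the formyl group of 11 by a one-carbon homologation of the Seyferth–Gilbert type, and 11 to the commercial dihydroxy aldehyde 10 by acetal protection. This gives ring B with its two oxygens in two routine steps.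

**9 ⇒ 8.** The C–I bond is cut. Both positions ortho to the hydroxyl of 8 are equivalent by symmetry and are the only free ring positions, so a mono-iodination can give only one product. The forward reaction must iodinate a very electron-rich phenol faster than electrophilic iodine attacks the chain.

**8 ⇒ 7 ⇒ 3 + 4 (through 5 and 6).** The silyl ether of 7 is a mask for the phenol. The aryl–CH2 bond of the chain is cut at the carbon flanked by both MOM ethers. That carbon is the most acidic ring position of 3, so directed lithiation gives 5, transmetalation gives arylcopper 6, and 6 displaces the primary allylic bromide of 4 without allylic transposition. The E,E geometry is bought with 4 and not made.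

**3 ⇒ 2 ⇒ 1.** The three equivalent oxygens of 1 are differentiated as two MOM ethers and one bulky silyl ether. The silyl group does not direct metalation and shields its neighbours, which leaves the position between the two acetals as the only good site.

## Alternatives that were turned down

Alternative 1: The C2–C3 bond is cut, leading to diazoketone A1, which has a diazoacetyl group on C4a and a 3,5-bis(silyloxy)benzyl group on O1. A chiral dirhodium tetracarboxylate of the Rh2(O2CR*)4 type would generate a rhodium carbene at C3 that inserts into one of the two enantiotopic benzylic C–H bonds next to O1, closing ring C and setting C2 in one event to give A2.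
- For: ring closure and stereocentre come together, the C–H bond is doubly activated (α to oxygen and benzylic), and the silyl ethers of A2 leave with buffered fluoride, which is gentler on the chain than acid. On these two points it is stronger than the chosen route.
- Against: a terminal diazoketone gives an acceptor-only carbene, the least selective class for enantiotopic C–H discrimination. The ether oxygen sits where a five-membered oxonium ylide can form and rearrange by 1,2-benzyl shift with ring contraction. The three trisubstituted alkenes and the electron-rich ring B are good carbene traps. A1 itself needs a ring A with four different substituents, so the C6/C8 and O1/O5 distinctions must be solved first.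
- Comparison: the chosen route gives no one-step closure with stereocontrol, but it offers symmetric intermediates and a catalytic reduction on a flat substrate with no competing carbene pathways.

Alternative 2: Ring A is built de novo from cyclobutenone A3, which carries the C2 stereocentre in its alkoxy substituent, and farnesyl siloxyalkyne A4. On heating, A3 opens to a vinylketene whose [2+2] addition to A4 joins the ketene carbonyl carbon to the farnesyl-bearing alkyne carbon (C5–C6) and the ketene α-carbon to the siloxy carbon (C7–C8). Four-electron ring opening and six-electron closure then form C4a–C5 and give phenol A5.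
- For: the chain position is fixed by construction, with no aromatic substitution at all. C2 would be set before A3 is assembled by a well-established asymmetric ketone reduction, which is more predictable than the late reduction chosen here. A5 is pseudo-symmetric, so the later acylation that closes ring C gives the same skeleton at either ortho position.
- Against: A3 and A4 each need several steps from unstable or specialised precursors. The stereocentre in A3 and A5 is a β-aryloxy ester that can eliminate on heating or with base. Ring C still has to be closed by an acid-mediated Friedel–Crafts acylation in the presence of the chain.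
- Comparison: the route is roughly twice as long, and it builds a benzene ring that is commercially available in symmetric form. The chosen route offers brevity and convergence instead of its early, secure stereocentre.

Alternative 3: The C4a–C5 bond is cut, leading to dihydropyranone A6, in which ring C and C2 already exist and a farnesylated β-keto ester side chain hangs on the carbon that becomes C8a. Base would generate the extended enolate of the pyranone, whose α-carbon (future C4a) attacks the side-chain ester. Loss of the ester alkoxide and enolisation then give aromatic ring A in A7.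
- For: it follows the biosynthetic folding, needs no aromatic substitution or heavy metal, gives ring A with free hydroxyls (two fewer protecting groups to remove at the end), and C2 could come from a catalytic asymmetric hetero-Diels–Alder reaction.
- Against: the most acidic site of A6 is the β-keto ester carbon, so a dianion is needed. Under those conditions the pyranone can open by retro-oxa-Michael reaction, which racemises C2 before and after aromatisation. C- versus O-acylation and the length of the synthesis of A6 add further uncertainty.
- Comparison: the chosen route never exposes the stereocentre to strong base and uses established catalytic steps. In exchange it accepts four acetal cleavages at the end.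

Key step: step 8

Assumption: the sense of induction in step 9 is assumed to be that (S)-DTBM-SEGPHOS delivers hydride to the face of C2 that gives the 2S product; this would be checked on a farnesyl-free model flavone and the antipodal ligand used if the sense proves opposite.

## Route

Step 1
Reactants: 1 phloroglucinol
Product: 2 3,5-bis(methoxymethoxy)phenol
Conditions: MOMCl (2.0 equiv), i-Pr2NEt (2.2 equiv), DMF, 0 °C to rt; chromatographic separation from mono- and tris-ethers
Reagents that add atoms: chloromethyl methyl ether (MOMCl), COCCl
Why: O-alkylation of a phenol with an α-chloro ether (Williamson type); with two equivalents the bis-ether should be the main product of the statistical mixture, and the mono-ether can be resubmitted.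

Step 2
Reactants: 2 3,5-bis(methoxymethoxy)phenol
Product: 3 [3,5-bis(methoxymethoxy)phenoxy]tri(propan-2-yl)silane
Conditions: TIPSCl, imidazole, DMF, rt
Reagents that add atoms: chlorotri(propan-2-yl)silane (TIPSCl), CC(C)[Si](Cl)(C(C)C)C(C)C
Why: Standard silylation of the remaining phenol; the bulky silyl ether survives n-BuLi, does not direct metalation and shields its two neighbouring ring positions.

Step 3
Reactants: 3 [3,5-bis(methoxymethoxy)phenoxy]tri(propan-2-yl)silane; 4 (2E,6E)-farnesyl bromide
Product: 7 {4-farnesyl-3,5-bis(methoxymethoxy)phenoxy}tri(propan-2-yl)silane, via aryllithium 5 (not isolated), via arylcopper 6 (not isolated)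
Conditions: n-BuLi (1.1 equiv), THF, 0 °C, 1 h; CuBr·SMe2 (1.1 equiv), −40 °C; then 4 (1.2 equiv), −40 to 0 °C
Reagents that add atoms: n-butyllithium, [Li]CCCC (supplies the Li of 5 and leaves no atoms in 7); copper monobromide dimethyl sulfide complex (CuBr·SMe2), CSC.[Cu]Br (supplies the Cu of 6 and leaves no atoms in 7)
Why: Directed ortho-metalation at the carbon chelated by both MOM ethers, transmetalation to monovalent copper, and SN2 substitution of the primary allylic bromide by the arylcopper, which should keep the linear connectivity and the E geometry; no stereocentre is formed.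

Step 4
Reactants: 7 {4-farnesyl-3,5-bis(methoxymethoxy)phenoxy}tri(propan-2-yl)silane
Product: 8 4-farnesyl-3,5-bis(methoxymethoxy)phenol
Conditions: Bu4NF (1.1 equiv), AcOH (1.1 equiv), THF, 0 °C to rt
Reagents that add atoms: none
Why: Fluoride cleavage of an aryl silyl ether; the acetic acid buffer keeps the electron-rich phenoxide from forming, and acetals and alkenes are inert.

Step 5
Reactants: 8 4-farnesyl-3,5-bis(methoxymethoxy)phenol
Product: 9 4-farnesyl-2-iodo-3,5-bis(methoxymethoxy)phenol
Conditions: N-iodosuccinimide (1.0 equiv), CH2Cl2, −78 to −20 °C, dark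
Reagents that add atoms: N-iodosuccinimide, O=C1CCC(=O)N1I
Why: Electrophilic aromatic iodination; the two free positions are equivalent and activated by three oxygens, so the ring should react far faster than the isolated alkenes, the MOM groups on both oxygens next to the chain rule out iodoetherification, and one equivalent at low temperature limits di-iodination.

Step 6
Reactants: 10 3,5-dihydroxybenzaldehyde
Product: 11 3,5-bis(methoxymethoxy)benzaldehyde
Conditions: MOMCl (2.5 equiv), i-Pr2NEt (3 equiv), CH2Cl2, 0 °C to rt
Reagents that add atoms: chloromethyl methyl ether (MOMCl), COCCl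
Why: Exhaustive O-alkylation of both phenols with an α-chloro ether; the aldehyde is untouched.

Step 7
Reactants: 11 3,5-bis(methoxymethoxy)benzaldehyde
Product: 12 1-ethynyl-3,5-bis(methoxymethoxy)benzene
Conditions: dimethyl (1-diazo-2-oxopropyl)phosphonate (1.3 equiv), K2CO3 (2 equiv), MeOH, 0 °C to rt
Reagents that add atoms: dimethyl (1-diazo-2-oxopropyl)phosphonate (Ohira–Bestmann reagent), COP(=O)(OC)C(=[N+]=[N-])C(C)=O (one carbon)
Why: Ohira–Bestmann variant of the Seyferth–Gilbert homologation; aryl aldehydes without α-hydrogens are its best substrates and the mild base leaves the acetals alone.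

Step 8
Reactants: 9 4-farnesyl-2-iodo-3,5-bis(methoxymethoxy)phenol; 12 1-ethynyl-3,5-bis(methoxymethoxy)benzene; 13 carbon monoxide
Product: 16 6-farnesyl-5,7-bis(methoxymethoxy)-2-[3,5-bis(methoxymethoxy)phenyl]-4H-chromen-4-one, via ynone 14 (not isolated), via enaminone 15 (not isolated)
Conditions: PdCl2(PPh3)2 (5 mol %), 12 (1.3 equiv), CO (10 bar), Et2NH, 100 °C, autoclave
Reagents that add atoms: diethylamine, CCNCC (supplies the NEt2 group of 15; leaves no atoms in 16)
Why: Zerovalent palladium, formed from PdCl2(PPh3)2 and the amine, inserts into the C–I bond of 9, CO 13 inserts to give an aroylpalladium iodide, and coupling with the amine-deprotonated alkyne 12 followed by reductive elimination gives ynone 14 (C4a–C4 and C4–C3). Et2NH adds conjugatively to 14 to give enaminone 15, and the ortho phenol oxygen attacks the amine-bearing carbon and expels Et2NH, so ring C is closed by a 6-endo addition–elimination (formally 6-endo-dig on the ynone) that forms O1–C2. The closest known reaction type is the palladium-catalysed carbonylative annulation of 2-iodophenols with terminal arylacetylenes to flavones in a secondary amine. No stereocentre is formed, the product being planar. CO insertion must outrun direct alkynylation of the arylpalladium, which the CO pressure, the copper-free conditions and the electron-rich, doubly ortho-substituted aryl group (fast migration to CO, slow direct coupling) should secure. Closure must be 6-endo and not 5-exo, which the enaminone pathway secures because the phenol can only displace the amine at the β-carbon. Site selectivity does not arise, since 9 has one C–I bond and its symmetry allows only one iodophenol; the chain alkenes are trisubstituted and meta to the C–Pd bond, so Heck-type insertion should not compete.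

Step 9
Reactants: 16 6-farnesyl-5,7-bis(methoxymethoxy)-2-[3,5-bis(methoxymethoxy)phenyl]-4H-chromen-4-one
Product: 18 (2S)-6-farnesyl-5,7-bis(methoxymethoxy)-2-[3,5-bis(methoxymethoxy)phenyl]chroman-4-one, via silyl enol ether 17 (not isolated)
Conditions: Cu(OAc)2·H2O (5 mol %), (S)-DTBM-SEGPHOS (5.5 mol %), HSiMe(OEt)2 (3 equiv), toluene, 0 °C to rt; then aq. citric acid, THF, 0 °C
Reagents that add atoms: diethoxy(methyl)silane, CCO[SiH](C)OCC (supplies the silyl group of 17 and the hydride at C2; no non-hydrogen atoms remain in 18)
Why: Copper hydride asymmetric conjugate reduction of a chromone: the bisphosphine-bound copper hydride adds hydride to C2 from the face chosen by the chiral ligand, the copper enolate is silylated to 17, which cannot open ring C, and mild acidic hydrolysis gives the ketone; isolated alkenes and acetals do not react with copper hydride.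

Step 10
Reactants: 18 (2S)-6-farnesyl-5,7-bis(methoxymethoxy)-2-[3,5-bis(methoxymethoxy)phenyl]chroman-4-one
Product: 19 (2S)-2-(3,5-dihydroxyphenyl)-6-farnesyl-5,7-dihydroxychroman-4-one (target)
Conditions: 3 M aq. HCl/MeOH (1:4), 40 °C, monitored closely; NaHCO3 quench
Reagents that add atoms: none
Why: Acid-catalysed transacetalisation of aryl MOM ethers to methanol; the conditions are acidic and not basic, so the C2 centre should hold, and dilute acid at moderate temperature should be tolerated by the prenyl-type chain for the short time needed.

## Compound list

1 | phloroglucinol (benzene-1,3,5-triol) | Oc1cc(O)cc(O)c1 | starting material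
2 | 3,5-bis(methoxymethoxy)phenol | COCOc1cc(O)cc(OCOC)c1 | intermediate
3 | [3,5-bis(methoxymethoxy)phenoxy]tri(propan-2-yl)silane | COCOc1cc(OCOC)cc(O[Si](C(C)C)(C(C)C)C(C)C)c1 | intermediate
4 | (2E,6E)-farnesyl bromide | CC(C)=CCC/C(C)=C/CC/C(C)=C/CBr | starting material
5 | [2,6-bis(methoxymethoxy)-4-(triisopropylsilyloxy)phenyl]lithium | [Li]c1c(OCOC)cc(O[Si](C(C)C)(C(C)C)C(C)C)cc1OCOC | intermediate
6 | [2,6-bis(methoxymethoxy)-4-(triisopropylsilyloxy)phenyl]copper | [Cu]c1c(OCOC)cc(O[Si](C(C)C)(C(C)C)C(C)C)cc1OCOC | intermediate
7 | {4-farnesyl-3,5-bis(methoxymethoxy)phenoxy}tri(propan-2-yl)silane | CC(C)=CCC/C(C)=C/CC/C(C)=C/Cc1c(OCOC)cc(O[Si](C(C)C)(C(C)C)C(C)C)cc1OCOC | intermediate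
8 | 4-farnesyl-3,5-bis(methoxymethoxy)phenol | CC(C)=CCC/C(C)=C/CC/C(C)=C/Cc1c(OCOC)cc(O)cc1OCOC | intermediate
9 | 4-farnesyl-2-iodo-3,5-bis(methoxymethoxy)phenol | CC(C)=CCC/C(C)=C/CC/C(C)=C/Cc1c(OCOC)cc(O)c(I)c1OCOC | intermediate
10 | 3,5-dihydroxybenzaldehyde | O=Cc1cc(O)cc(O)c1 | starting material
11 | 3,5-bis(methoxymethoxy)benzaldehyde | O=Cc1cc(OCOC)cc(OCOC)c1 | intermediate
12 | 1-ethynyl-3,5-bis(methoxymethoxy)benzene | C#Cc1cc(OCOC)cc(OCOC)c1 | intermediate
13 | carbon monoxide | [C-]#[O+] | starting material
14 | 1-[3-farnesyl-6-hydroxy-2,4-bis(methoxymethoxy)phenyl]-3-[3,5-bis(methoxymethoxy)phenyl]prop-2-yn-1-one | CC(C)=CCC/C(C)=C/CC/C(C)=C/Cc1c(OCOC)cc(O)c(C(=O)C#Cc2cc(OCOC)cc(OCOC)c2)c1OCOC | intermediate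
15 | 3-(diethylamino)-1-[3-farnesyl-6-hydroxy-2,4-bis(methoxymethoxy)phenyl]-3-[3,5-bis(methoxymethoxy)phenyl]prop-2-en-1-one (enaminone alkene geometry not fixed) | CC(C)=CCC/C(C)=C/CC/C(C)=C/Cc1c(OCOC)cc(O)c(C(=O)C=C(N(CC)CC)c2cc(OCOC)cc(OCOC)c2)c1OCOC | intermediate
16 | 6-farnesyl-5,7-bis(methoxymethoxy)-2-[3,5-bis(methoxymethoxy)phenyl]-4H-chromen-4-one | CC(C)=CCC/C(C)=C/CC/C(C)=C/Cc1c(OCOC)cc2c(c1OCOC)C(=O)C=C(c1cc(OCOC)cc(OCOC)c1)O2 | intermediate
17 | (2S)-4-[diethoxy(methyl)silyloxy]-6-farnesyl-5,7-bis(methoxymethoxy)-2-[3,5-bis(methoxymethoxy)phenyl]-2H-chromene | CC(C)=CCC/C(C)=C/CC/C(C)=C/Cc1c(OCOC)cc2c(c1OCOC)C(O[Si](C)(OCC)OCC)=C[C@@H](c1cc(OCOC)cc(OCOC)c1)O2 | intermediate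
18 | (2S)-6-farnesyl-5,7-bis(methoxymethoxy)-2-[3,5-bis(methoxymethoxy)phenyl]chroman-4-one | CC(C)=CCC/C(C)=C/CC/C(C)=C/Cc1c(OCOC)cc2c(c1OCOC)C(=O)C[C@@H](c1cc(OCOC)cc(OCOC)c1)O2 | intermediate
19 | (2S)-2-(3,5-dihydroxyphenyl)-5,7-dihydroxy-6-[(2E,6E)-3,7,11-trimethyldodeca-2,6,10-trien-1-yl]chroman-4-one | CC(C)=CCC/C(C)=C/CC/C(C)=C/Cc1c(O)cc2c(c1O)C(=O)C[C@@H](c1cc(O)cc(O)c1)O2 | target

## Step count and least certain steps

Total step count: 10. Longest linear sequence: 8 steps (from 1 through steps 1, 2, 3, 4, 5, 8, 9 and 10); the alkyne branch (steps 6 and 7) joins at step 8.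

**Step 8 (key step).** Most likely failures are capture of the aroylpalladium intermediate by the amine solvent before the alkyne couples, alkyne coupling before CO insertion followed by cyclisation to a five-membered ring, and sluggish oxidative addition at the electron-rich, doubly ortho-substituted C–I bond with loss of the alkyne by oligomerisation. Fallback, setting out from 9 and 12 and returning at 14 and then 16: the same ynone is made without palladium or CO. Alkyne 12 is deprotonated (n-BuLi, THF, −78 °C) and acylated with N-methoxy-N-methylcarbamoyl chloride to give Weinreb ynamide F1. Iodophenol 9 is deprotonated with MeMgCl (LiCl, THF, −20 °C) and subjected to iodine–magnesium exchange with i-PrMgCl to give the magnesiated phenoxide F2. Acylation of F2 by F1 gives ynone 14, now isolated, and brief treatment with Et2NH in EtOH closes it through 15 to flavone 16.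

**Step 9.** Hydride transfer to a 5,7-dialkoxy-2-aryl vinylogous ester may be slow, facial discrimination may be insufficient, or the configuration may erode by ring opening of the enolate during work-up. Fallback, setting out from 16 and returning at 18: non-selective conjugate reduction with LiBH(s-Bu)3 (lithium tri-sec-butylborohydride; THF, −78 °C, AcOH quench) gives the racemic flavanone F3, which is resolved by preparative chromatography on a polysaccharide chiral stationary phase to give 18. The (2R) antipode F4 is re-equilibrated to F3 with mild base through reversible ring opening and recycled.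

**Step 10.** Protonation of the chain alkenes may lead to cyclisation onto the freed 5-OH or 7-OH or to hydration, and forcing the last hindered ring A acetal may erode C2 by reversible ring opening. Fallback, setting out from 18 and returning at 19: a non-protic silyl-transfer deprotection. TMSOTf and 2,2′-bipyridyl (CH2Cl2, 0 °C) exchange each aryl MOM group for a trimethylsilyl group to give the tetrakis(trimethylsilyl) ether F5, which is hydrolysed with water in THF at rt to 19.

**Step 5.** Electrophilic iodine may attack the trisubstituted alkenes in competition with the ring, or a second iodination may occur at the other ortho position. Fallback, setting out from 8 and returning at 9: the iodine is introduced through an aryl anion. Phenol 8 is converted to its 1-ethoxyethyl ether F6 (ethyl vinyl ether, pyridinium p-toluenesulfonate, CH2Cl2; racemic at the acetal carbon). n-BuLi (THF, 0 °C) lithiates one of the two equivalent ring positions flanked by two acetal oxygens to give aryllithium F7, and I2 at −78 °C gives iodide F8. Pyridinium p-toluenesulfonate in MeOH at rt removes only the more labile 1-ethoxyethyl group to give 9.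

**Step 3.** Substitution may occur at the γ-carbon of the allylic bromide to give the branched isomer, the E geometry of the proximal alkene may be lost, or bromide 4 may homocouple. Fallback, setting out from 3 (through 5) and returning at 7: a palladium-catalysed cross-coupling replaces the cuprate substitution. Aryllithium 5 is transmetalated with ZnCl2 to the arylzinc chloride F9, which is coupled with 4 under Pd(PPh3)4 (THF, 0 °C to rt) in a Negishi-type allylation known to give the linear product with retention of alkene geometry.

## Further compounds

F1 | step 8 | N-methoxy-N-methyl-3-[3,5-bis(methoxymethoxy)phenyl]prop-2-ynamide | CON(C)C(=O)C#Cc1cc(OCOC)cc(OCOC)c1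
F2 | step 8 | chloromagnesium 2-(chloromagnesio)-4-farnesyl-3,5-bis(methoxymethoxy)phenoxide | CC(C)=CCC/C(C)=C/CC/C(C)=C/Cc1c(OCOC)cc(O[Mg]Cl)c([Mg]Cl)c1OCOC
F3 | step 9 | racemic 6-farnesyl-5,7-bis(methoxymethoxy)-2-[3,5-bis(methoxymethoxy)phenyl]chroman-4-one | CC(C)=CCC/C(C)=C/CC/C(C)=C/Cc1c(OCOC)cc2c(c1OCOC)C(=O)CC(c1cc(OCOC)cc(OCOC)c1)O2
F4 | step 9 | (2R)-6-farnesyl-5,7-bis(methoxymethoxy)-2-[3,5-bis(methoxymethoxy)phenyl]chroman-4-one | CC(C)=CCC/C(C)=C/CC/C(C)=C/Cc1c(OCOC)cc2c(c1OCOC)C(=O)C[C@H](c1cc(OCOC)cc(OCOC)c1)O2
F5 | step 10 | (2S)-6-farnesyl-5,7-bis(trimethylsilyloxy)-2-[3,5-bis(trimethylsilyloxy)phenyl]chroman-4-one | CC(C)=CCC/C(C)=C/CC/C(C)=C/Cc1c(O[Si](C)(C)C)cc2c(c1O[Si](C)(C)C)C(=O)C[C@@H](c1cc(O[Si](C)(C)C)cc(O[Si](C)(C)C)c1)O2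
F6 | step 5 | 5-(1-ethoxyethoxy)-2-farnesyl-1,3-bis(methoxymethoxy)benzene | CC(C)=CCC/C(C)=C/CC/C(C)=C/Cc1c(OCOC)cc(OC(C)OCC)cc1OCOC
F7 | step 5 | [6-(1-ethoxyethoxy)-3-farnesyl-2,4-bis(methoxymethoxy)phenyl]lithium | CC(C)=CCC/C(C)=C/CC/C(C)=C/Cc1c(OCOC)cc(OC(C)OCC)c([Li])c1OCOC
F8 | step 5 | 1-(1-ethoxyethoxy)-4-farnesyl-2-iodo-3,5-bis(methoxymethoxy)benzene | CC(C)=CCC/C(C)=C/CC/C(C)=C/Cc1c(OCOC)cc(OC(C)OCC)c(I)c1OCOC
F9 | step 3 | [2,6-bis(methoxymethoxy)-4-(triisopropylsilyloxy)phenyl]zinc chloride | Cl[Zn]c1c(OCOC)cc(O[Si](C(C)C)(C(C)C)C(C)C)cc1OCOC
A1 | alternative 1 | 2-diazo-1-{2-[3,5-bis(tert-butyldimethylsilyloxy)benzyloxy]-4,6-bis(tert-butyldimethylsilyloxy)-5-farnesylphenyl}ethan-1-one | CC(C)=CCC/C(C)=C/CC/C(C)=C/Cc1c(O[Si](C)(C)C(C)(C)C)cc(OCc2cc(O[Si](C)(C)C(C)(C)C)cc(O[Si](C)(C)C(C)(C)C)c2)c(C(=O)C=[N+]=[N-])c1O[Si](C)(C)C(C)(C)C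
A2 | alternative 1 | (2S)-6-farnesyl-5,7-bis(tert-butyldimethylsilyloxy)-2-[3,5-bis(tert-butyldimethylsilyloxy)phenyl]chroman-4-one | CC(C)=CCC/C(C)=C/CC/C(C)=C/Cc1c(O[Si](C)(C)C(C)(C)C)cc2c(c1O[Si](C)(C)C(C)(C)C)C(=O)C[C@@H](c1cc(O[Si](C)(C)C(C)(C)C)cc(O[Si](C)(C)C(C)(C)C)c1)O2
A3 | alternative 2 | methyl (3S)-3-[3,5-bis(methoxymethoxy)phenyl]-3-[(3-oxocyclobut-1-en-1-yl)oxy]propanoate | O=C1CC(O[C@@H](CC(=O)OC)c2cc(OCOC)cc(OCOC)c2)=C1
A4 | alternative 2 | triisopropyl{[(4E,8E)-5,9,13-trimethyltetradeca-4,8,12-trien-1-yn-1-yl]oxy}silane | CC(C)=CCC/C(C)=C/CC/C(C)=C/CC#CO[Si](C(C)C)(C(C)C)C(C)C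
A5 | alternative 2 | methyl (3S)-3-[3,5-bis(methoxymethoxy)phenyl]-3-[4-farnesyl-3-hydroxy-5-(triisopropylsilyloxy)phenoxy]propanoate | CC(C)=CCC/C(C)=C/CC/C(C)=C/Cc1c(O)cc(O[C@@H](CC(=O)OC)c2cc(OCOC)cc(OCOC)c2)cc1O[Si](C(C)C)(C(C)C)C(C)C
A6 | alternative 3 | methyl 2-farnesyl-3-oxo-4-{(2S)-2-[3,5-bis(methoxymethoxy)phenyl]-4-oxo-3,4-dihydro-2H-pyran-6-yl}butanoate (mixture of epimers at the ester α-carbon) | CC(C)=CCC/C(C)=C/CC/C(C)=C/CC(C(=O)OC)C(=O)CC1=CC(=O)C[C@@H](c2cc(OCOC)cc(OCOC)c2)O1
A7 | alternative 3 | (2S)-6-farnesyl-5,7-dihydroxy-2-[3,5-bis(methoxymethoxy)phenyl]chroman-4-one | CC(C)=CCC/C(C)=C/CC/C(C)=C/Cc1c(O)cc2c(c1O)C(=O)C[C@@H](c1cc(OCOC)cc(OCOC)c1)O2
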